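**Retrosynthetic overview**
1. Target 15 ⇒ mono-angelate 14 + angelic acid 12: the C10–O bond is made last by a palladium-catalysed allylic C–H angeloyloxylation with 1,3-transposition (Δ9 → Δ8), which sets C10.
2. 14 ⇒ diol 11 (C6 acylation) ⇒ diene-diol 10: the seven-membered ring is closed by ring-closing metathesis (C9=C10) onto a preformed cyclopentane.
3. 10 ⇒ ketol 9/8 (isopropyl addition sets C4) ⇒ 3-methylcyclopentenone 4 + silylacetylene 5 + aldehyde 3: enantioselective conjugate addition/anti-aldol sets C1, C5 and C6.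
4. 3 ⇒ crotonaldehyde 1 + styryltrifluoroborate 2: organocatalytic conjugate styrylation sets C8.
5. Ring order: the five-membered ring is bought, the seven-membered ring is formed second.

Assumption: positions are numbered as in the daucane skeleton (C1 angular-methyl carbon, C4 carbinol with isopropyl, C5 ring-fusion CH, C6 and C10 ester carbons, C8=C9 olefin); α means the face opposite the angular methyl. The route is a proposal and has not been run.

Step 1
Reactants: 1 (E)-but-2-enal (crotonaldehyde); 2 potassium (E)-styryltrifluoroborate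
Product: 3 (3S,4E)-3-methyl-5-phenylpent-4-enal
Conditions: (2R,5R)-5-benzyl-2-tert-butyl-3-methylimidazolidin-4-one·HCl (20 mol %; the enantiomer that gives the S aldehyde), HF (48% aq., 1 equiv), DME, −20 °C
Reagents that add atoms: none
Why: Iminium-ion organocatalysis (MacMillan-type conjugate vinylation): the imidazolidinone shields one face of the (E)-iminium of 1, so the styryl group of the fluoride-activated trifluoroborate adds to the β-carbon and sets the S centre that becomes C8.

Step 2
Reactants: 4 3-methylcyclopent-2-en-1-one; 5 trimethylsilylacetylene; 3 (3S,4E)-3-methyl-5-phenylpent-4-enal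
Product: 8 (2S,3S)-2-[(1S,3S,4E)-1-hydroxy-3-methyl-5-phenylpent-4-en-1-yl]-3-methyl-3-[1-(trimethylsilyl)ethenyl]cyclopentan-1-one, via silylvinylalane 6 (not isolated), via aluminium enolate 7 (not isolated)
Conditions: 5, i-Bu2AlH, hexane/THF, 55 °C; then 4, Cu(OTf)2 (5 mol %), chiral sulfonate-bearing imidazolinium salt (6 mol %, NHC precursor, enantiomer giving the S adduct), THF, −50 °C; then 3 (2 equiv), −78 → −40 °C; aq. Rochelle salt
Reagents that add atoms: none
Why: Hydroalumination places aluminium on the silicon-bearing carbon, the NHC–copper-catalysed enantioselective conjugate addition (Hoveyda type) sets the quaternary C1, and the regiodefined aluminium enolate undergoes a closed Zimmerman–Traxler aldol with 3 on the face anti to the bulky 1-silylvinyl group (side chain cis to the methyl) with the anti relationship expected of a cyclic E-enolate, setting C5 and C6.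

Step 3
Reactants: 8 (2S,3S)-2-[(1S,3S,4E)-1-hydroxy-3-methyl-5-phenylpent-4-en-1-yl]-3-methyl-3-[1-(trimethylsilyl)ethenyl]cyclopentan-1-one
Product: 9 (2S,3R)-3-ethenyl-2-[(1S,3S,4E)-1-hydroxy-3-methyl-5-phenylpent-4-en-1-yl]-3-methylcyclopentan-1-one
Conditions: CF3CO2H (5 equiv), CH2Cl2, 0 °C, 1 h
Reagents that add atoms: none
Why: Electrophilic ipso-protodesilylation of the vinylsilane through the β-silyl-stabilised cation unmasks the plain vinyl group without touching a stereocentre (the descriptor at C3 changes only through priorities).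

Step 4
Reactants: 9 (2S,3R)-3-ethenyl-2-[(1S,3S,4E)-1-hydroxy-3-methyl-5-phenylpent-4-en-1-yl]-3-methylcyclopentan-1-one
Product: 10 (1R,2S,3R)-3-ethenyl-2-[(1S,3S,4E)-1-hydroxy-3-methyl-5-phenylpent-4-en-1-yl]-3-methyl-1-(propan-2-yl)cyclopentan-1-ol
Conditions: i-PrMgCl (3 equiv), LaCl3·2LiCl (1 equiv), THF, −20 → 0 °C
Reagents that add atoms: isopropylmagnesium chloride CC(C)[Mg]Cl
Why: Lanthanum-promoted Grignard 1,2-addition suppresses enolisation and reduction, and the nucleophile attacks the cyclopentanone face anti to the adjacent C5 side chain, giving the tertiary alcohol cis to that chain (C4 R).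

Step 5
Reactants: 10 (1R,2S,3R)-3-ethenyl-2-[(1S,3S,4E)-1-hydroxy-3-methyl-5-phenylpent-4-en-1-yl]-3-methyl-1-(propan-2-yl)cyclopentan-1-ol
Product: 11 (3R,3aS,4S,6S,8aR)-6,8a-dimethyl-3-(propan-2-yl)-1,2,3,3a,4,5,6,8a-octahydroazulene-3,4-diol (dauc-9-ene-4β,6α-diol with 8β-methyl)
Conditions: second-generation Grubbs catalyst (H2IMes)(PCy3)Cl2Ru=CHPh (5 mol %), CH2Cl2 (2 mM), 40 °C
Reagents that add atoms: none
Why: Ring-closing olefin metathesis of the vinyl and styryl termini (styrene lost) closes the cis-cycloheptene C9=C10 on the trans-1,2-disubstituted cyclopentane, so the trans ring fusion is inherited and no stereocentre changes.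

Step 6
Reactants: 11 (3R,3aS,4S,6S,8aR)-6,8a-dimethyl-3-(propan-2-yl)-1,2,3,3a,4,5,6,8a-octahydroazulene-3,4-diol; 12 angelic acid ((2Z)-2-methylbut-2-enoic acid)
Product: 14 (3R,3aS,4S,6S,8aR)-3-hydroxy-6,8a-dimethyl-3-(propan-2-yl)-1,2,3,3a,4,5,6,8a-octahydroazulen-4-yl (2Z)-2-methylbut-2-enoate, via mixed anhydride 13 (not isolated)
Conditions: 12 (3 equiv), 2,4,6-trichlorobenzoyl chloride (3 equiv), Et3N (6 equiv), toluene, rt, 2 h; then 11, 75 °C
Reagents that add atoms: none
Why: Yamaguchi-type mixed-anhydride esterification without a nucleophilic amine catalyst acylates only the secondary C6 hydroxyl (the tertiary C4 hydroxyl is inert) and preserves the Z geometry of the angelate.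

Step 7
Reactants: 14 (3R,3aS,4S,6S,8aR)-3-hydroxy-6,8a-dimethyl-3-(propan-2-yl)-1,2,3,3a,4,5,6,8a-octahydroazulen-4-yl (2Z)-2-methylbut-2-enoate; 12 angelic acid
Product: 15 (3R,3aS,4S,8R,8aS)-3-hydroxy-6,8a-dimethyl-3-(propan-2-yl)-1,2,3,3a,4,5,8,8a-octahydroazulene-4,8-diyl bis[(2Z)-2-methylbut-2-enoate] (CNP0183261.1)
Conditions: 12 (4 equiv), Pd(OAc)2 (10 mol %, pre-stirred with 12), 1,2-bis(phenylsulfinyl)ethane (10 mol %), 2,6-dimethyl-1,4-benzoquinone (2 equiv), 1,4-dioxane, 45 °C
Reagents that add atoms: none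
Why: Proposed new method: an electrophilic divalent palladium–bis-sulfoxide carboxylate should bind the only unconjugated olefin (C9=C10) on its α face (the β face is blocked by the C1 and C8 methyls), the Pd-bound angelate removes the single allylic hydrogen H8 (also α) by concerted metalation–deprotonation to give the C8–C9–C10 π-allyl, and quinone-promoted inner-sphere C–O reductive elimination at the less substituted terminus C10 delivers the 10α-angelate and the Δ8 trisubstituted olefin (a net suprafacial 1,3-shift that forms the key C–O bond and sets C10); the closest known reactions are White-type sulfoxide/Pd(OAc)2 allylic C–H esterification of terminal olefins and Pd(OAc)2/benzoquinone allylic acetoxylation of simple cycloalkenes, neither shown for an internal olefin with one tertiary allylic C–H and a complex Z-enoic acid.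

**Compound list**
1 | (E)-but-2-enal | C/C=C/C=O | starting material
2 | potassium (E)-styryltrifluoroborate | [K+].F[B-](F)(F)/C=C/c1ccccc1 | starting material
3 | (3S,4E)-3-methyl-5-phenylpent-4-enal | O=CC[C@H](C)/C=C/c1ccccc1 | intermediate
4 | 3-methylcyclopent-2-en-1-one | CC1=CC(=O)CC1 | starting material
5 | trimethylsilylacetylene | C#C[Si](C)(C)C | starting material
6 | [1-(trimethylsilyl)ethenyl]bis(2-methylpropyl)aluminium | C=C([Si](C)(C)C)[Al](CC(C)C)CC(C)C | intermediate
7 | bis(2-methylpropyl)aluminium (3S)-3-methyl-3-[1-(trimethylsilyl)ethenyl]cyclopent-1-en-1-olate | C=C([Si](C)(C)C)[C@@]1(C)CCC(O[Al](CC(C)C)CC(C)C)=C1 | intermediate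
8 | (2S,3S)-2-[(1S,3S,4E)-1-hydroxy-3-methyl-5-phenylpent-4-en-1-yl]-3-methyl-3-[1-(trimethylsilyl)ethenyl]cyclopentan-1-one | C=C([Si](C)(C)C)[C@@]1(C)CCC(=O)[C@@H]1[C@@H](O)C[C@H](C)/C=C/c1ccccc1 | intermediate
9 | (2S,3R)-3-ethenyl-2-[(1S,3S,4E)-1-hydroxy-3-methyl-5-phenylpent-4-en-1-yl]-3-methylcyclopentan-1-one | C=C[C@@]1(C)CCC(=O)[C@@H]1[C@@H](O)C[C@H](C)/C=C/c1ccccc1 | intermediate
10 | (1R,2S,3R)-3-ethenyl-2-[(1S,3S,4E)-1-hydroxy-3-methyl-5-phenylpent-4-en-1-yl]-3-methyl-1-(propan-2-yl)cyclopentan-1-ol | C=C[C@@]1(C)CC[C@@](O)(C(C)C)[C@@H]1[C@@H](O)C[C@H](C)/C=C/c1ccccc1 | intermediate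
11 | (3R,3aS,4S,6S,8aR)-6,8a-dimethyl-3-(propan-2-yl)-1,2,3,3a,4,5,6,8a-octahydroazulene-3,4-diol | O[C@H]1C[C@H](C)C=C[C@@]2(C)CC[C@@](O)(C(C)C)[C@H]12 | intermediate
12 | angelic acid, (2Z)-2-methylbut-2-enoic acid | C/C=C(/C)C(=O)O | starting material
13 | (2Z)-2-methylbut-2-enoic 2,4,6-trichlorobenzoic anhydride | C/C=C(/C)C(=O)OC(=O)c1c(Cl)cc(Cl)cc1Cl | intermediate
14 | (3R,3aS,4S,6S,8aR)-3-hydroxy-6,8a-dimethyl-3-(propan-2-yl)-1,2,3,3a,4,5,6,8a-octahydroazulen-4-yl (2Z)-2-methylbut-2-enoate | C/C=C(/C)C(=O)O[C@H]1C[C@H](C)C=C[C@@]2(C)CC[C@@](O)(C(C)C)[C@H]12 | intermediate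
15 | (3R,3aS,4S,8R,8aS)-3-hydroxy-6,8a-dimethyl-3-(propan-2-yl)-1,2,3,3a,4,5,8,8a-octahydroazulene-4,8-diyl bis[(2Z)-2-methylbut-2-enoate] | C/C=C(/C)C(=O)O[C@H]1CC(C)=C[C@@H](OC(=O)/C(C)=C\C)[C@@]2(C)CC[C@@](O)(C(C)C)[C@H]12 | target

**Step count**
Total steps: 7. Longest linear sequence: 7 steps (1 → 3 → 8 → 9 → 10 → 11 → 14 → 15); 6 steps counted from enone 4.

**Three steps most likely to fail**

Step 2 (three-component conjugate addition/aldol). The aluminium enolate may be sluggish towards 3, excess alane may consume the aldehyde, and the anti and facial selectivities are argued by analogy. The fallback separates the two events and changes the enolate metal. It sets out from 4 and 5 and runs the same conjugate addition to 7, which is quenched with Me3SiOTf to isolate the enol silane F1. MeLi in THF at 0 °C cleaves F1 to the lithium enolate F2. ZnCl2 converts F2 into the chlorozinc enolate F3. Addition of 3 at −78 °C then gives the anti aldol through a tighter closed transition state, and the fallback returns to the route at 8.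

Step 3 (acidic protodesilylation). The ketol and the styrene are acid-sensitive, and protonation at the terminal carbon instead of the ipso carbon would give a cation next to the quaternary centre that can rearrange. The fallback moves the desilylation to a later stage and uses a nucleophilic mechanism. It sets out from 8, which is treated directly under the conditions of step 4 (i-PrMgCl, LaCl3·2LiCl) to give the silylated diol F4. Bu4NF (3 equiv) with KOt-Bu (0.2 equiv) in DMSO at 80 °C then removes the silyl group by fluoride/alkoxide-induced cleavage, with no carbonyl or acid present, and the fallback returns to the route at 10.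

Step 7 (proposed new C–H angeloyloxylation). An internal olefin binds the metal weakly and the tertiary C–H is hard to cleave. The π-allyl may lose a β-hydrogen to give a diene, or close the C–O bond at C8 instead of C10. The angelates could also isomerise to tiglates. The fallback uses known chemistry and sets out from 11. mCPBA with NaHCO3 in CH2Cl2 at 0 °C epoxidises the C9=C10 olefin from the α face to give the 9α,10α-epoxide F5. Et2Al(TMP) (5 equiv) in toluene at 0 °C → rt removes the syn H8 and opens the oxirane to the 10α-allylic alcohol, the triol F6. Double acylation of the two secondary hydroxyls of F6 with the mixed anhydride 13 (conditions of step 6, larger excess, 80 °C) returns to the route at 15.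

**Further compounds**
F1 | step 2 | trimethyl{[(3S)-3-methyl-3-[1-(trimethylsilyl)ethenyl]cyclopent-1-en-1-yl]oxy}silane | C=C([Si](C)(C)C)[C@@]1(C)CCC(O[Si](C)(C)C)=C1
F2 | step 2 | lithium (3S)-3-methyl-3-[1-(trimethylsilyl)ethenyl]cyclopent-1-en-1-olate | C=C([Si](C)(C)C)[C@@]1(C)CCC(O[Li])=C1
F3 | step 2 | chlorozinc (3S)-3-methyl-3-[1-(trimethylsilyl)ethenyl]cyclopent-1-en-1-olate | C=C([Si](C)(C)C)[C@@]1(C)CCC(O[Zn]Cl)=C1
F4 | step 3 | (1R,2S,3S)-2-[(1S,3S,4E)-1-hydroxy-3-methyl-5-phenylpent-4-en-1-yl]-3-methyl-1-(propan-2-yl)-3-[1-(trimethylsilyl)ethenyl]cyclopentan-1-ol | C=C([Si](C)(C)C)[C@@]1(C)CC[C@@](O)(C(C)C)[C@@H]1[C@@H](O)C[C@H](C)/C=C/c1ccccc1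
F5 | step 7 | 9α,10α-epoxide of 11 (oxirane on the face opposite the angular methyl; daucane numbering) | O[C@H]1C[C@H](C)[C@H]2O[C@H]2[C@@]3(C)CC[C@@](O)(C(C)C)[C@H]13
F6 | step 7 | (3R,3aS,4S,8R,8aS)-6,8a-dimethyl-3-(propan-2-yl)-1,2,3,3a,4,5,8,8a-octahydroazulene-3,4,8-triol | O[C@H]1CC(C)=C[C@@H](O)[C@@]2(C)CC[C@@](O)(C(C)C)[C@H]12
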